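**Strategy**

Units: 1 is the 4-hydroxyphenyl flavan, 2 sits on its C6, 3 on its C4, 4 is terminal. The route rests on cutting C4–C4a of unit 2, the diarylmethine carbon joining ring A of unit 2 to C6 of unit 1. One iminium-catalysed Friedel–Crafts alkylation–hemiacetalisation joins 3,5-bis(benzyloxy)phenol to an (E)-cinnamaldehyde carrying the future ring A of unit 1 (two benzyl ethers, one para silyl ether), closes the pyran ring as a lactol and sets C4. That centre relays C2 and C3 of the all-cis ring C. The same cascade, repeated with an enal made from (−)-epicatechin, builds unit 1 and attaches dimer 3–4.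

Key step: step 4

Remark: the target is read from its SMILES as having an all-cis (2,3-cis-3,4-cis) ring C in unit 1 as in unit 2, with unit 3 (2,3-cis-3,4-trans) bonded from C4 to C6 of unit 4. Bn = benzyl, TIPS = triisopropylsilyl. Compounds 1, 9, 15, 28 and all reagents are taken as commercial. Lactol and hemiketal carbons are written without configuration because they are mixtures that vanish in the next operation.

**Route**

Step 1
Reactants: 1 3,5-bis(benzyloxy)phenol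
Product: 3 2,6-bis(benzyloxy)-4-hydroxybenzaldehyde, via iminium salt 2 (not isolated)
Conditions: POCl3, DMF, 0 °C to rt; then aq NaOAc, rt
Reagents that add atoms: N,N-dimethylformamide, CN(C)C=O; water, O
Why: Vilsmeier–Haack formylation of a 3,5-dialkoxyphenol is expected to go mainly para to the hydroxyl, between the two ether groups, and the minor chelated ortho isomer should be separable by chromatography.

Step 2
Reactants: 3 2,6-bis(benzyloxy)-4-hydroxybenzaldehyde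
Product: 4 2,6-bis(benzyloxy)-4-(triisopropylsilyloxy)benzaldehyde
Conditions: TIPSCl, imidazole, DMF, 0 °C to rt
Reagents that add atoms: chlorotriisopropylsilane, CC(C)[Si](Cl)(C(C)C)C(C)C
Why: Silyl ether formation at the acidic, unhindered phenol marks the one oxygen that can later be freed by fluoride without touching the benzyl ethers.

Step 3
Reactants: 4 2,6-bis(benzyloxy)-4-(triisopropylsilyloxy)benzaldehyde
Product: 5 (E)-3-[2,6-bis(benzyloxy)-4-(triisopropylsilyloxy)phenyl]prop-2-enal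
Conditions: Ph3P=CHCHO, toluene, 100 °C
Reagents that add atoms: (triphenylphosphoranylidene)acetaldehyde, O=CC=P(c1ccccc1)(c1ccccc1)c1ccccc1
Why: Wittig olefination with the stabilised formylmethylene ylide adds two carbons under neutral conditions and should give the (E)-enal, as stabilised ylides do.

Step 4
Reactants: 1 3,5-bis(benzyloxy)phenol (1.5 equiv); 5 (E)-3-[2,6-bis(benzyloxy)-4-(triisopropylsilyloxy)phenyl]prop-2-enal
Product: 7 (4R)-5,7-bis(benzyloxy)-4-[2,6-bis(benzyloxy)-4-(triisopropylsilyloxy)phenyl]chroman-2-ol (both anomers), via aldehyde 6 (not isolated)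
Conditions: (R)-α,α-diphenylprolinol trimethylsilyl ether (20 mol%), PhCO2H (20 mol%), toluene, 0 °C to rt
Reagents that add atoms: none
Why: The amine condenses with enal 5 to an (E)-iminium ion, an ortho carbon of phenol 1 adds to its β-carbon to form C4–C4a, and rearomatisation and hydrolysis give aldehyde 6. The closest known reaction is the prolinol-silyl-ether-catalysed Friedel–Crafts alkylation of electron-rich phenols and naphthols with enals that ends in lactol formation. The pyran ring closes by 6-exo-trig addition of the phenol oxygen to the aldehyde (hemiacetalisation, O1–C2). C4, the only new defined stereocentre, is set by the catalyst, whose diphenyl(silyloxy)methyl group covers one face of the iminium ion so that the (R)-catalyst should deliver the arene to the face that gives (4R). The step needs ortho and not para alkylation of 1, which the substrate secures because the para carbon lies between two benzyloxy groups and the two ortho carbons are equivalent. The enal aryl group carries its only non-benzyl oxygen para to the new bond, so the later annulation of unit 1 can give only the C4-to-C6 linkage.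

Step 5
Reactants: 7 lactol
Product: 8 (4R)-5,7-bis(benzyloxy)-4-[2,6-bis(benzyloxy)-4-(triisopropylsilyloxy)phenyl]chroman-2-one
Conditions: Ag2CO3 on Celite, toluene, 80 °C
Reagents that add atoms: none
Why: Fétizon oxidation converts a lactol into the lactone under neutral conditions, so C4, the silyl ether and the electron-rich rings are left alone.

Step 6
Reactants: 8 lactone; 9 4-bromo-1,2-bis(benzyloxy)benzene
Product: 11 (4R)-5,7-bis(benzyloxy)-2-[3,4-bis(benzyloxy)phenyl]-4-[2,6-bis(benzyloxy)-4-(triisopropylsilyloxy)phenyl]-4H-chromene, via hemiketal 10 (not isolated)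
Conditions: 9, n-BuLi, THF, −78 °C; CeCl3, −78 °C; then 8, −78 to −40 °C; aq NH4Cl; crude, p-TsOH·H2O (cat.), 4 Å MS, toluene, rt
Reagents that add atoms: none
Why: Organocerium addition puts one aryl group on the lactone carbonyl without enolising it, and acid-catalysed dehydration of the 2-aryl-2-chromanol gives the conjugated 4H-chromene with C4 untouched.

Step 7
Reactants: 11 4H-chromene
Product: 13 (2R,3S,4R)-5,7-bis(benzyloxy)-2-[3,4-bis(benzyloxy)phenyl]-4-[2,6-bis(benzyloxy)-4-(triisopropylsilyloxy)phenyl]chroman-3-ol (2,3-trans-3,4-trans), via alkylborane 12 (not isolated)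
Conditions: BH3·THF, THF, 0 °C to rt; then NaOH, H2O2, 0 °C
Reagents that add atoms: hydrogen peroxide, OO
Why: Hydroboration–oxidation of the enol ether places boron on C3 and adds H and B syn from the face opposite the bulky 4-aryl group, which sets C2 (aryl cis to the 4-aryl group) and C3 (hydroxyl trans to both aryl groups).

Step 8
Reactants: 13 silyl ether
Product: 14 (2R,3S,4R)-5,7-bis(benzyloxy)-4-[2,6-bis(benzyloxy)-4-hydroxyphenyl]-2-[3,4-bis(benzyloxy)phenyl]chroman-3-ol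
Conditions: TBAF, AcOH, THF, 0 °C
Reagents that add atoms: none
Why: Buffered fluoride desilylation frees the single phenol para to C4 of unit 2 while all benzyl ethers stay.

Step 9
Reactants: 15 (−)-epicatechin
Product: 16 (2R,3R)-5,7-bis(benzyloxy)-2-[3,4-bis(benzyloxy)phenyl]chroman-3-ol
Conditions: BnBr, K2CO3, DMF, 0 °C to rt
Reagents that add atoms: benzyl bromide, BrCc1ccccc1
Why: Williamson etherification with a carbonate base benzylates the four phenols only, the secondary alcohol and both stereocentres being untouched.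

Step 10
Reactants: 16 tetra-O-benzylepicatechin
Product: 17 (2R,3R)-3,5,7-tris(benzyloxy)-2-[3,4-bis(benzyloxy)phenyl]chromane
Conditions: NaH, BnBr, Bu4NI (cat.), DMF, 0 °C to rt
Reagents that add atoms: benzyl bromide, BrCc1ccccc1
Why: Williamson etherification of the sodium alkoxide protects O3 so that units 3 and 4 carry no free hydroxyl through the later organometallic and oxidation steps.

Step 11
Reactants: 17 penta-O-benzylepicatechin
Product: 18 (2R,3R)-8-bromo-3,5,7-tris(benzyloxy)-2-[3,4-bis(benzyloxy)phenyl]chromane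
Conditions: NBS, CH2Cl2, −78 to −20 °C
Reagents that add atoms: N-bromosuccinimide, O=C1CCC(=O)N1Br
Why: Electrophilic aromatic bromination of 5,7-dialkoxyflavans at low temperature is known to go to C8, which leaves C6 as the only nucleophilic carbon of the future unit 4.

Step 12
Reactants: 17 penta-O-benzylepicatechin
Product: 19 (2R,3R)-8-iodo-3,5,7-tris(benzyloxy)-2-[3,4-bis(benzyloxy)phenyl]chromane
Conditions: NIS, CH2Cl2, −20 to 0 °C
Reagents that add atoms: N-iodosuccinimide, O=C1CCC(=O)N1I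
Why: Electrophilic aromatic iodination follows the same C8 preference and caps the future unit 3 with a halogen that exchanges with lithium faster than bromine does.

Step 13
Reactants: 19 8-iodo flavan
Product: 20 (2R,3R,4S)-4-(2-ethoxyethoxy)-8-iodo-3,5,7-tris(benzyloxy)-2-[3,4-bis(benzyloxy)phenyl]chromane (3,4-trans)
Conditions: DDQ, EtOCH2CH2OH, CH2Cl2, rt
Reagents that add atoms: 2-ethoxyethanol, CCOCCO
Why: DDQ-mediated benzylic oxidation at C4 followed by capture of the cation by the alcohol trans to the 3-benzyloxy group is the standard entry to 4-alkoxyflavans.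

Step 14
Reactants: 20 4-alkoxy flavan; 18 8-bromo flavan (3 equiv)
Product: 21 dimer 3–4: C4 of the 8-iodo unit (3,4-trans) bonded to C6 of the 8-bromo unit, all hydroxyls benzylated
Conditions: TMSOTf (cat.), CH2Cl2, −78 to −40 °C; then Et3N
Reagents that add atoms: none
Why: Lewis-acid-mediated Friedel–Crafts coupling of the flavan-4-yl cation from 20 with the excess C8-blocked nucleophile 18 can engage only C6, and attack trans to the 3-benzyloxy group of the 2,3-cis cation sets C4 of unit 3.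

Step 15
Reactants: 21 iodo bromo dimer
Product: 23 dimer 3–4 with a formyl group on C8 of unit 3, via aryllithium 22 (not isolated)
Conditions: n-BuLi (1.0 equiv), THF, −78 °C; then DMF, −78 to 0 °C; aq NH4Cl
Reagents that add atoms: N,N-dimethylformamide, CN(C)C=O
Why: Iodine–lithium exchange is much faster than bromine–lithium exchange, so one equivalent of n-BuLi should metalate only C8 of unit 3, and the aryllithium is formylated by DMF.

Step 16
Reactants: 23 dimer aldehyde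
Product: 24 dimer 3–4 with an (E)-3-oxoprop-1-enyl group on C8 of unit 3
Conditions: Ph3P=CHCHO, toluene, 100 °C
Reagents that add atoms: (triphenylphosphoranylidene)acetaldehyde, O=CC=P(c1ccccc1)(c1ccccc1)c1ccccc1
Why: Wittig olefination with the stabilised ylide gives the (E)-enal, as in step 3.

Step 17
Reactants: 14 phenol; 24 dimer enal
Product: 26 lactol of unit 1: 5,7-bis(benzyloxy)chroman-2-ol with unit 2 on C6 and dimer 3–4 on C4 (both anomers), via aldehyde 25 (not isolated)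
Conditions: (R)-α,α-diphenylprolinol trimethylsilyl ether (30 mol%), PhCO2H (30 mol%), toluene, rt
Reagents that add atoms: none
Why: The same iminium-catalysed Friedel–Crafts alkylation–hemiacetalisation as in step 4 joins an ortho carbon of phenol 14 (the para position is occupied by unit 2 and the two ortho carbons are equivalent) to the β-carbon of enal 24, the (R)-catalyst setting C4 of unit 1 in the same sense as in step 4 and the lactol closing by 6-exo-trig attack.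

Step 18
Reactants: 26 lactol
Product: 27 lactone of unit 1 (chroman-2-one)
Conditions: Ag2CO3 on Celite, toluene, 80 °C
Reagents that add atoms: none
Why: Fétizon oxidation takes lactols far faster than secondary alcohols, so the free 3-hydroxyl of unit 2 should survive.

Step 19
Reactants: 27 lactone; 28 1-(benzyloxy)-4-bromobenzene
Product: 30 4H-chromene of unit 1 carrying 4-(benzyloxy)phenyl on C2, via hemiketal 29 (not isolated)
Conditions: 28, n-BuLi, THF, −78 °C; CeCl3, −78 °C; then 27, −78 to −40 °C; aq NH4Cl; crude, p-TsOH·H2O (cat.), 4 Å MS, toluene, rt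
Reagents that add atoms: none
Why: Organocerium addition to the lactone and acid-catalysed dehydration repeat step 6, the free hydroxyl of unit 2 only consuming one equivalent of reagent and the aryl bromide being inert at −78 °C.

Step 20
Reactants: 30 4H-chromene
Product: 32 diol in which ring C of unit 1 is 2,3-trans-3,4-trans like ring C of unit 2, via alkylborane 31 (not isolated)
Conditions: BH3·THF, THF, 0 °C to rt; then NaOH, H2O2, 0 °C
Reagents that add atoms: hydrogen peroxide, OO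
Why: Hydroboration–oxidation adds H and B syn from the face opposite the 4-aryl group (dimer 3–4), which sets C2 and C3 of unit 1 exactly as step 7 did for unit 2.

Step 21
Reactants: 32 diol
Product: 33 bis(flavan-3-one) carrying a C3 ketone in ring C of unit 1 plus one in ring C of unit 2
Conditions: Dess–Martin periodinane, NaHCO3, CH2Cl2, 0 °C to rt
Reagents that add atoms: none
Why: Dess–Martin oxidation converts both secondary alcohols into ketones under buffered conditions, and C2 and C4 should hold because the 2,4-cis diaryl arrangement is the stable one.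

Step 22
Reactants: 33 diketone
Product: 34 protected target (all-cis ring C in unit 1 as in unit 2, seventeen benzyl ethers, bromine on C8 of unit 4)
Conditions: LiBH(sec-Bu)3, THF, −78 °C; aq NH4Cl
Reagents that add atoms: none
Why: The bulky hydride reduces each flavan-3-one from the face opposite the two cis aryl groups at C2 and C4, so both new 3-hydroxyls end up cis to them, the known oxidation–reduction inversion of flavan-3-ols.

Step 23
Reactants: 34 protected target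
Product: 35 target CNP0103636.2
Conditions: H2 (1 atm), Pd(OH)2/C, Et3N, THF/MeOH/H2O, rt
Reagents that add atoms: none
Why: Catalytic hydrogenolysis removes the seventeen benzyl ethers and the aryl bromide in one operation, Et3N taking up the HBr so that the acid-labile interflavan bonds are not exposed to acid.

**Compound list**

1 | 3,5-bis(benzyloxy)phenol | Oc1cc(OCc2ccccc2)cc(OCc2ccccc2)c1 | starting material
2 | [2,6-bis(benzyloxy)-4-hydroxybenzylidene]dimethyliminium dichlorophosphate | C[N+](C)=Cc1c(OCc2ccccc2)cc(O)cc1OCc1ccccc1.[O-]P(Cl)(Cl)=O | intermediate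
3 | 2,6-bis(benzyloxy)-4-hydroxybenzaldehyde | O=Cc1c(OCc2ccccc2)cc(O)cc1OCc1ccccc1 | intermediate
4 | 2,6-bis(benzyloxy)-4-(triisopropylsilyloxy)benzaldehyde | O=Cc1c(OCc2ccccc2)cc(O[Si](C(C)C)(C(C)C)C(C)C)cc1OCc1ccccc1 | intermediate
5 | (E)-3-[2,6-bis(benzyloxy)-4-(triisopropylsilyloxy)phenyl]prop-2-enal | O=C/C=C/c1c(OCc2ccccc2)cc(O[Si](C(C)C)(C(C)C)C(C)C)cc1OCc1ccccc1 | intermediate
6 | (3S)-3-[2,4-bis(benzyloxy)-6-hydroxyphenyl]-3-[2,6-bis(benzyloxy)-4-(triisopropylsilyloxy)phenyl]propanal | O=CC[C@H](c1c(OCc9ccccc9)cc(O[Si](C(C)C)(C(C)C)C(C)C)cc1OCc9ccccc9)c1c(OCc9ccccc9)cc(OCc9ccccc9)cc1O | intermediate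
7 | (4R)-5,7-bis(benzyloxy)-4-[2,6-bis(benzyloxy)-4-(triisopropylsilyloxy)phenyl]chroman-2-ol, anomers | OC1C[C@H](c2c(OCc9ccccc9)cc(O[Si](C(C)C)(C(C)C)C(C)C)cc2OCc9ccccc9)c2c(OCc9ccccc9)cc(OCc9ccccc9)cc2O1 | intermediate
8 | (4R)-5,7-bis(benzyloxy)-4-[2,6-bis(benzyloxy)-4-(triisopropylsilyloxy)phenyl]chroman-2-one | O=C1C[C@H](c2c(OCc9ccccc9)cc(O[Si](C(C)C)(C(C)C)C(C)C)cc2OCc9ccccc9)c2c(OCc9ccccc9)cc(OCc9ccccc9)cc2O1 | intermediate
9 | 4-bromo-1,2-bis(benzyloxy)benzene | Brc1ccc(OCc2ccccc2)c(OCc2ccccc2)c1 | starting material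
10 | (4R)-5,7-bis(benzyloxy)-2-[3,4-bis(benzyloxy)phenyl]-4-[2,6-bis(benzyloxy)-4-(triisopropylsilyloxy)phenyl]chroman-2-ol, C2 epimers | OC1(c2ccc(OCc9ccccc9)c(OCc9ccccc9)c2)C[C@H](c2c(OCc9ccccc9)cc(O[Si](C(C)C)(C(C)C)C(C)C)cc2OCc9ccccc9)c2c(OCc9ccccc9)cc(OCc9ccccc9)cc2O1 | intermediate
11 | (4R)-5,7-bis(benzyloxy)-2-[3,4-bis(benzyloxy)phenyl]-4-[2,6-bis(benzyloxy)-4-(triisopropylsilyloxy)phenyl]-4H-chromene | C1(c2ccc(OCc9ccccc9)c(OCc9ccccc9)c2)=C[C@H](c2c(OCc9ccccc9)cc(O[Si](C(C)C)(C(C)C)C(C)C)cc2OCc9ccccc9)c2c(OCc9ccccc9)cc(OCc9ccccc9)cc2O1 | intermediate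
12 | C3-boryl adduct of 11 (boron trans to both aryl groups) | CC(C)[Si](C(C)C)(C(C)C)Oc1cc(OCc9ccccc9)c(c(OCc9ccccc9)c1)[C@@H]4c5c(OCc9ccccc9)cc(OCc9ccccc9)cc5O[C@H](c5ccc(OCc9ccccc9)c(OCc9ccccc9)c5)[C@H]4B | intermediate
13 | (2R,3S,4R)-5,7-bis(benzyloxy)-2-[3,4-bis(benzyloxy)phenyl]-4-[2,6-bis(benzyloxy)-4-(triisopropylsilyloxy)phenyl]chroman-3-ol | CC(C)[Si](C(C)C)(C(C)C)Oc1cc(OCc9ccccc9)c(c(OCc9ccccc9)c1)[C@@H]4c5c(OCc9ccccc9)cc(OCc9ccccc9)cc5O[C@H](c5ccc(OCc9ccccc9)c(OCc9ccccc9)c5)[C@H]4O | intermediate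
14 | (2R,3S,4R)-5,7-bis(benzyloxy)-4-[2,6-bis(benzyloxy)-4-hydroxyphenyl]-2-[3,4-bis(benzyloxy)phenyl]chroman-3-ol | Oc1cc(OCc9ccccc9)c(c(OCc9ccccc9)c1)[C@@H]4c5c(OCc9ccccc9)cc(OCc9ccccc9)cc5O[C@H](c5ccc(OCc9ccccc9)c(OCc9ccccc9)c5)[C@H]4O | intermediate
15 | (−)-epicatechin, (2R,3R) | O[C@@H]1Cc2c(O)cc(O)cc2O[C@@H]1c1ccc(O)c(O)c1 | starting material
16 | (2R,3R)-5,7-bis(benzyloxy)-2-[3,4-bis(benzyloxy)phenyl]chroman-3-ol | O[C@@H]1Cc2c(OCc9ccccc9)cc(OCc9ccccc9)cc2O[C@@H]1c1ccc(OCc9ccccc9)c(OCc9ccccc9)c1 | intermediate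
17 | (2R,3R)-3,5,7-tris(benzyloxy)-2-[3,4-bis(benzyloxy)phenyl]chromane | O(Cc9ccccc9)[C@@H]1Cc2c(OCc9ccccc9)cc(OCc9ccccc9)cc2O[C@@H]1c1ccc(OCc9ccccc9)c(OCc9ccccc9)c1 | intermediate
18 | (2R,3R)-8-bromo-3,5,7-tris(benzyloxy)-2-[3,4-bis(benzyloxy)phenyl]chromane | O(Cc9ccccc9)[C@@H]1Cc2c(OCc9ccccc9)cc(OCc9ccccc9)c(Br)c2O[C@@H]1c1ccc(OCc9ccccc9)c(OCc9ccccc9)c1 | intermediate
19 | (2R,3R)-8-iodo-3,5,7-tris(benzyloxy)-2-[3,4-bis(benzyloxy)phenyl]chromane | O(Cc9ccccc9)[C@@H]1Cc2c(OCc9ccccc9)cc(OCc9ccccc9)c(I)c2O[C@@H]1c1ccc(OCc9ccccc9)c(OCc9ccccc9)c1 | intermediate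
20 | (2R,3R,4S)-4-(2-ethoxyethoxy)-8-iodo-3,5,7-tris(benzyloxy)-2-[3,4-bis(benzyloxy)phenyl]chromane | Ic1c(OCc9ccccc9)cc(OCc9ccccc9)c2c1O[C@H](c1ccc(OCc9ccccc9)c(OCc9ccccc9)c1)[C@H](OCc9ccccc9)[C@H]2OCCOCC | intermediate
21 | dimer 3–4, 8-iodo on unit 3, 8-bromo on unit 4, C4 (unit 3, 3,4-trans) to C6 (unit 4) | Ic1c(OCc9ccccc9)cc(OCc9ccccc9)c2c1O[C@H](c1ccc(OCc9ccccc9)c(OCc9ccccc9)c1)[C@H](OCc9ccccc9)[C@H]2c1c(OCc9ccccc9)c(Br)c2c(c1OCc9ccccc9)C[C@@H](OCc9ccccc9)[C@@H](c1ccc(OCc9ccccc9)c(OCc9ccccc9)c1)O2 | intermediate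
22 | dimer 3–4 lithiated at C8 of unit 3 | [Li]c1c(OCc9ccccc9)cc(OCc9ccccc9)c2c1O[C@H](c1ccc(OCc9ccccc9)c(OCc9ccccc9)c1)[C@H](OCc9ccccc9)[C@H]2c1c(OCc9ccccc9)c(Br)c2c(c1OCc9ccccc9)C[C@@H](OCc9ccccc9)[C@@H](c1ccc(OCc9ccccc9)c(OCc9ccccc9)c1)O2 | intermediate
23 | dimer 3–4 with formyl on C8 of unit 3 | O=Cc1c(OCc9ccccc9)cc(OCc9ccccc9)c2c1O[C@H](c1ccc(OCc9ccccc9)c(OCc9ccccc9)c1)[C@H](OCc9ccccc9)[C@H]2c1c(OCc9ccccc9)c(Br)c2c(c1OCc9ccccc9)C[C@@H](OCc9ccccc9)[C@@H](c1ccc(OCc9ccccc9)c(OCc9ccccc9)c1)O2 | intermediate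
24 | dimer 3–4 with (E)-3-oxoprop-1-enyl on C8 of unit 3 | O=C/C=C/c1c(OCc9ccccc9)cc(OCc9ccccc9)c2c1O[C@H](c1ccc(OCc9ccccc9)c(OCc9ccccc9)c1)[C@H](OCc9ccccc9)[C@H]2c1c(OCc9ccccc9)c(Br)c2c(c1OCc9ccccc9)C[C@@H](OCc9ccccc9)[C@@H](c1ccc(OCc9ccccc9)c(OCc9ccccc9)c1)O2 | intermediate
25 | open-chain adduct: 3-(dimer 3–4 C8-yl)-3-[ring A of unit 1, free phenol, unit 2 para to it]propanal, C4 of unit 1 set | Oc3cc(OCc9ccccc9)c([C@@H]4c5c(OCc9ccccc9)cc(OCc9ccccc9)cc5O[C@H](c5ccc(OCc9ccccc9)c(OCc9ccccc9)c5)[C@H]4O)c(OCc9ccccc9)c3[C@@H](c3c(OCc9ccccc9)cc(OCc9ccccc9)c4c3O[C@H](c3ccc(OCc9ccccc9)c(OCc9ccccc9)c3)[C@H](OCc9ccccc9)[C@H]4c3c(OCc9ccccc9)c(Br)c4c(c3OCc9ccccc9)C[C@@H](OCc9ccccc9)[C@@H](c3ccc(OCc9ccccc9)c(OCc9ccccc9)c3)O4)CC=O | intermediate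
26 | lactol of unit 1 (chroman-2-ol, anomers) with unit 2 on C6 and dimer 3–4 on C4 | OC2Oc3cc(OCc9ccccc9)c([C@@H]4c5c(OCc9ccccc9)cc(OCc9ccccc9)cc5O[C@H](c5ccc(OCc9ccccc9)c(OCc9ccccc9)c5)[C@H]4O)c(OCc9ccccc9)c3[C@@H](c3c(OCc9ccccc9)cc(OCc9ccccc9)c4c3O[C@H](c3ccc(OCc9ccccc9)c(OCc9ccccc9)c3)[C@H](OCc9ccccc9)[C@H]4c3c(OCc9ccccc9)c(Br)c4c(c3OCc9ccccc9)C[C@@H](OCc9ccccc9)[C@@H](c3ccc(OCc9ccccc9)c(OCc9ccccc9)c3)O4)C2 | intermediate
27 | lactone of unit 1 (chroman-2-one) with unit 2 on C6 and dimer 3–4 on C4 | O=C2Oc3cc(OCc9ccccc9)c([C@@H]4c5c(OCc9ccccc9)cc(OCc9ccccc9)cc5O[C@H](c5ccc(OCc9ccccc9)c(OCc9ccccc9)c5)[C@H]4O)c(OCc9ccccc9)c3[C@@H](c3c(OCc9ccccc9)cc(OCc9ccccc9)c4c3O[C@H](c3ccc(OCc9ccccc9)c(OCc9ccccc9)c3)[C@H](OCc9ccccc9)[C@H]4c3c(OCc9ccccc9)c(Br)c4c(c3OCc9ccccc9)C[C@@H](OCc9ccccc9)[C@@H](c3ccc(OCc9ccccc9)c(OCc9ccccc9)c3)O4)C2 | intermediate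
28 | 1-(benzyloxy)-4-bromobenzene | Brc1ccc(OCc2ccccc2)cc1 | starting material
29 | hemiketal of unit 1: 2-[4-(benzyloxy)phenyl]chroman-2-ol, C2 epimers | OC2(c1ccc(OCc9ccccc9)cc1)Oc3cc(OCc9ccccc9)c([C@@H]4c5c(OCc9ccccc9)cc(OCc9ccccc9)cc5O[C@H](c5ccc(OCc9ccccc9)c(OCc9ccccc9)c5)[C@H]4O)c(OCc9ccccc9)c3[C@@H](c3c(OCc9ccccc9)cc(OCc9ccccc9)c4c3O[C@H](c3ccc(OCc9ccccc9)c(OCc9ccccc9)c3)[C@H](OCc9ccccc9)[C@H]4c3c(OCc9ccccc9)c(Br)c4c(c3OCc9ccccc9)C[C@@H](OCc9ccccc9)[C@@H](c3ccc(OCc9ccccc9)c(OCc9ccccc9)c3)O4)C2 | intermediate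
30 | 4H-chromene of unit 1 with 4-(benzyloxy)phenyl on C2 | C2(c1ccc(OCc9ccccc9)cc1)Oc3cc(OCc9ccccc9)c([C@@H]4c5c(OCc9ccccc9)cc(OCc9ccccc9)cc5O[C@H](c5ccc(OCc9ccccc9)c(OCc9ccccc9)c5)[C@H]4O)c(OCc9ccccc9)c3[C@@H](c3c(OCc9ccccc9)cc(OCc9ccccc9)c4c3O[C@H](c3ccc(OCc9ccccc9)c(OCc9ccccc9)c3)[C@H](OCc9ccccc9)[C@H]4c3c(OCc9ccccc9)c(Br)c4c(c3OCc9ccccc9)C[C@@H](OCc9ccccc9)[C@@H](c3ccc(OCc9ccccc9)c(OCc9ccccc9)c3)O4)C=2 | intermediate
31 | C3-boryl adduct of unit 1 (boron trans to both aryl groups), hydroxyl of unit 2 held as its borate | O(Cc9ccccc9)c1ccc([C@H]2Oc3cc(OCc9ccccc9)c([C@@H]4c5c(OCc9ccccc9)cc(OCc9ccccc9)cc5O[C@H](c5ccc(OCc9ccccc9)c(OCc9ccccc9)c5)[C@H]4OB)c(OCc9ccccc9)c3[C@@H](c3c(OCc9ccccc9)cc(OCc9ccccc9)c4c3O[C@H](c3ccc(OCc9ccccc9)c(OCc9ccccc9)c3)[C@H](OCc9ccccc9)[C@H]4c3c(OCc9ccccc9)c(Br)c4c(c3OCc9ccccc9)C[C@@H](OCc9ccccc9)[C@@H](c3ccc(OCc9ccccc9)c(OCc9ccccc9)c3)O4)[C@@H]2B)cc1 | intermediate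
32 | diol in which ring C of unit 1 is 2,3-trans-3,4-trans like ring C of unit 2 | O(Cc9ccccc9)c1ccc([C@H]2Oc3cc(OCc9ccccc9)c([C@@H]4c5c(OCc9ccccc9)cc(OCc9ccccc9)cc5O[C@H](c5ccc(OCc9ccccc9)c(OCc9ccccc9)c5)[C@H]4O)c(OCc9ccccc9)c3[C@@H](c3c(OCc9ccccc9)cc(OCc9ccccc9)c4c3O[C@H](c3ccc(OCc9ccccc9)c(OCc9ccccc9)c3)[C@H](OCc9ccccc9)[C@H]4c3c(OCc9ccccc9)c(Br)c4c(c3OCc9ccccc9)C[C@@H](OCc9ccccc9)[C@@H](c3ccc(OCc9ccccc9)c(OCc9ccccc9)c3)O4)[C@@H]2O)cc1 | intermediate
33 | bis(flavan-3-one) carrying a C3 ketone in ring C of unit 1 plus one in ring C of unit 2, 2,4-cis aryl groups in both | O(Cc9ccccc9)c1ccc([C@H]2Oc3cc(OCc9ccccc9)c([C@@H]4c5c(OCc9ccccc9)cc(OCc9ccccc9)cc5O[C@H](c5ccc(OCc9ccccc9)c(OCc9ccccc9)c5)C4=O)c(OCc9ccccc9)c3[C@@H](c3c(OCc9ccccc9)cc(OCc9ccccc9)c4c3O[C@H](c3ccc(OCc9ccccc9)c(OCc9ccccc9)c3)[C@H](OCc9ccccc9)[C@H]4c3c(OCc9ccccc9)c(Br)c4c(c3OCc9ccccc9)C[C@@H](OCc9ccccc9)[C@@H](c3ccc(OCc9ccccc9)c(OCc9ccccc9)c3)O4)C2=O)cc1 | intermediate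
34 | protected target: all-cis ring C in unit 1 as in unit 2, seventeen benzyl ethers, 8-bromo on unit 4 | O(Cc9ccccc9)c1ccc([C@H]2Oc3cc(OCc9ccccc9)c([C@@H]4c5c(OCc9ccccc9)cc(OCc9ccccc9)cc5O[C@H](c5ccc(OCc9ccccc9)c(OCc9ccccc9)c5)[C@@H]4O)c(OCc9ccccc9)c3[C@@H](c3c(OCc9ccccc9)cc(OCc9ccccc9)c4c3O[C@H](c3ccc(OCc9ccccc9)c(OCc9ccccc9)c3)[C@H](OCc9ccccc9)[C@H]4c3c(OCc9ccccc9)c(Br)c4c(c3OCc9ccccc9)C[C@@H](OCc9ccccc9)[C@@H](c3ccc(OCc9ccccc9)c(OCc9ccccc9)c3)O4)[C@H]2O)cc1 | intermediate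
35 | CNP0103636.2 | Oc1ccc([C@H]2Oc3cc(O)c([C@@H]4c5c(O)cc(O)cc5O[C@H](c5ccc(O)c(O)c5)[C@@H]4O)c(O)c3[C@@H](c3c(O)cc(O)c4c3O[C@H](c3ccc(O)c(O)c3)[C@H](O)[C@H]4c3c(O)cc4c(c3O)C[C@@H](O)[C@@H](c3ccc(O)c(O)c3)O4)[C@H]2O)cc1 | target

**Step count and risks**

Total step count: 23. Longest linear sequence: 15 steps (steps 1 to 8, then 17 to 23).

Steps most likely to fail:

1. Step 4. Addition of the phenol to a hindered iminium ion that is strongly stabilised by three oxygen donors may be slow, so that an uncatalysed background reaction lowers the facial selectivity and alkylation para to the hydroxyl competes. Fallback, setting out from 1 and 4 and returning at 7: phenol 1 would be turned into its bromomagnesium phenoxide (EtMgBr, toluene) and condensed at the chelated ortho carbon with aldehyde 4 to give [2,4-bis(benzyloxy)-6-hydroxyphenyl][2,6-bis(benzyloxy)-4-(triisopropylsilyloxy)phenyl]methanol F1. Mild acid would release the ortho-quinone methide F2, and the enamine formed from acetaldehyde and the diphenylprolinol silyl ether (enantiomer chosen for the 4R product) would add to its methide carbon. Hydrolysis and ring closure would then give lactol 7. The aryl–C4 bond is thus made by carbonyl addition and the C3–C4 bond by enamine addition, so neither the iminium ion nor the ortho/para question arises.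

2. Step 17. The two large partners may combine too slowly for the catalyst to keep control, so C4 of unit 1 could form with poor diastereoselectivity or the enal could decompose first. Fallback, setting out from 14 and 21 and returning at 26: phenol 14 would be ortho-formylated (MgCl2, Et3N, paraformaldehyde) to the salicylaldehyde F3. Aryllithium 22, made from 21 as in step 15 and used in excess to cover the two hydroxyls, would add to it to give the diarylmethanol F4. Its ortho-quinone methide F5, released by mild acid, would be trapped by the acetaldehyde enamine of the diphenylprolinol silyl ether as above, and hydrolysis and ring closure would return lactol 26.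

3. Step 19. The first adduct may collapse to the keto phenoxide in the flask and take up a second aryl group, or the reagent may exchange with the aryl bromide, on material that is costly at this stage. Fallback, setting out from 27 and returning at 29: lactone 27 would be opened with MeNH(OMe)·HCl/AlMe3 to the phenolic N-methoxy-N-methylamide F6. Excess 4-(benzyloxy)phenyllithium would then stop at the ketone stage through the chelated tetrahedral adduct (Weinreb ketone synthesis). On work-up the keto phenol closes to hemiketal 29, which rejoins step 19 at the dehydration.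

**Further compounds**

F1 | step 4 | [2,4-bis(benzyloxy)-6-hydroxyphenyl][2,6-bis(benzyloxy)-4-(triisopropylsilyloxy)phenyl]methanol | OC(c1c(O)cc(OCc9ccccc9)cc1OCc9ccccc9)c1c(OCc9ccccc9)cc(O[Si](C(C)C)(C(C)C)C(C)C)cc1OCc9ccccc9
F2 | step 4 | ortho-quinone methide from F1 | O=C1C=C(OCc9ccccc9)C=C(OCc9ccccc9)C1=Cc1c(OCc9ccccc9)cc(O[Si](C(C)C)(C(C)C)C(C)C)cc1OCc9ccccc9
F3 | step 17 | salicylaldehyde from 14 (formyl ortho to the phenol) | O=Cc1c(O)cc(OCc9ccccc9)c([C@@H]4c5c(OCc9ccccc9)cc(OCc9ccccc9)cc5O[C@H](c5ccc(OCc9ccccc9)c(OCc9ccccc9)c5)[C@H]4O)c1OCc9ccccc9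
F4 | step 17 | diarylmethanol from F3 and 22 | OC(c3c(OCc9ccccc9)cc(OCc9ccccc9)c4c3O[C@H](c3ccc(OCc9ccccc9)c(OCc9ccccc9)c3)[C@H](OCc9ccccc9)[C@H]4c3c(OCc9ccccc9)c(Br)c4c(c3OCc9ccccc9)C[C@@H](OCc9ccccc9)[C@@H](c3ccc(OCc9ccccc9)c(OCc9ccccc9)c3)O4)c1c(O)cc(OCc9ccccc9)c([C@@H]4c5c(OCc9ccccc9)cc(OCc9ccccc9)cc5O[C@H](c5ccc(OCc9ccccc9)c(OCc9ccccc9)c5)[C@H]4O)c1OCc9ccccc9
F5 | step 17 | ortho-quinone methide from F4 | O=C1C=C(OCc9ccccc9)C([C@@H]4c5c(OCc9ccccc9)cc(OCc9ccccc9)cc5O[C@H](c5ccc(OCc9ccccc9)c(OCc9ccccc9)c5)[C@H]4O)=C(OCc9ccccc9)C1=Cc3c(OCc9ccccc9)cc(OCc9ccccc9)c4c3O[C@H](c3ccc(OCc9ccccc9)c(OCc9ccccc9)c3)[C@H](OCc9ccccc9)[C@H]4c3c(OCc9ccccc9)c(Br)c4c(c3OCc9ccccc9)C[C@@H](OCc9ccccc9)[C@@H](c3ccc(OCc9ccccc9)c(OCc9ccccc9)c3)O4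
F6 | step 19 | phenolic N-methoxy-N-methylamide from 27 | Oc3cc(OCc9ccccc9)c([C@@H]4c5c(OCc9ccccc9)cc(OCc9ccccc9)cc5O[C@H](c5ccc(OCc9ccccc9)c(OCc9ccccc9)c5)[C@H]4O)c(OCc9ccccc9)c3[C@@H](c3c(OCc9ccccc9)cc(OCc9ccccc9)c4c3O[C@H](c3ccc(OCc9ccccc9)c(OCc9ccccc9)c3)[C@H](OCc9ccccc9)[C@H]4c3c(OCc9ccccc9)c(Br)c4c(c3OCc9ccccc9)C[C@@H](OCc9ccccc9)[C@@H](c3ccc(OCc9ccccc9)c(OCc9ccccc9)c3)O4)CC(=O)N(C)OC
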